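**Strategy**

Both prenyl groups on C3' of the six-membered triketone ring (C1' carries the terpene, C5' the isobutyryl group) are disconnected back to the neighbouring C2' and C4' oxygens. In the aromatic form of that ring C3' is the one unsubstituted carbon and sits ortho to both oxygens, so a bis(1,1-dimethylallyl) ether can hand over its two allyl units to C3' by consecutive aromatic Claisen shifts on warming, creating the quaternary centre and dearomatising the ring in a single operation. The precursor is a cis-fused hexahydrodibenzofuran, built from (R)-carvone and phloroisobutyrophenone, in which the C6' oxygen is tied to the terpene's tertiary carbon; hydroxide opens this ring at the end.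

Key step: step 11

Assumption: the C5 units are taken from commercial 3-chloro-3-methylbut-1-yne (the chloride of 2-methylbut-3-yn-2-ol), which avoids a separate activation of the alcohol.
Remark: locants C1'–C6' are those of the triketone ring of the target; C3' corresponds to C2 of the dibenzofuran intermediates. In step 11 the ether on the C2' oxygen is drawn as shifting first; the other order leads to the same product.
Remark: the aryl ether must be cis to the isopropenyl group for the Claisen shift to place the aryl group correctly, and the etherification inverts, so trans-carveol is needed and is made from carvone by reduction and inversion.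

**Route**

Step 1
Reactants: 1 (R)-(−)-carvone
Product: 2 (1R,5R)-cis-carveol
Conditions: NaBH4, CeCl3·7H2O, MeOH, −20 to 0 °C
Reagents that add atoms: none
Why: Luche reduction adds hydride 1,2 to the enone, and axial delivery on the half-chair with a pseudo-equatorial isopropenyl group sets C1 with the hydroxyl cis to that group.

Step 2
Reactants: 2 (1R,5R)-cis-carveol
Product: 3 (1S,5R)-trans-carveyl 4-nitrobenzoate
Conditions: 4-nitrobenzoic acid, PPh3, DIAD, THF, 0 °C to rt
Reagents that add atoms: 4-nitrobenzoic acid, O=C(O)c1ccc(cc1)[N+](=O)[O-]
Why: In this Mitsunobu reaction the carboxylate displaces the alkoxyphosphonium group by SN2 at C1, so the configuration there is inverted and the oxygen ends up trans to the isopropenyl group.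

Step 3
Reactants: 3 (1S,5R)-trans-carveyl 4-nitrobenzoate
Product: 4 (1S,5R)-trans-carveol
Conditions: K2CO3 (cat.), MeOH, rt
Reagents that add atoms: none
Why: Base-catalysed transesterification (methanolysis) breaks the acyl–oxygen bond of the electron-poor benzoate, so the inverted C1 configuration is untouched.

Step 4
Reactants: 5 phloroisobutyrophenone
Product: 6 4-O-TBS-phloroisobutyrophenone
Conditions: TBSCl (1.05 equiv), imidazole, DMF, 0 °C
Reagents that add atoms: tert-butyldimethylsilyl chloride, CC(C)(C)[Si](C)(C)Cl
Why: Selective silylation is expected because the hydroxyl para to the acyl group is the most acidic and least hindered, whereas the two equivalent ortho phenols are flanked by and hydrogen-bonded to the ketone.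

Step 5
Reactants: 4 (1S,5R)-trans-carveol; 6 4-O-TBS-phloroisobutyrophenone
Product: 7 aryl (1R,5R)-cis-carveyl ether
Conditions: PPh3, DIAD, THF, 0 °C to rt (6 in slight excess)
Reagents that add atoms: none
Why: In this Mitsunobu etherification one of the two equivalent ortho phenols attacks the activated allylic alcohol by SN2 with inversion at C1, which places the ether oxygen cis to the isopropenyl group, while the remaining phenol stays chelated to the ketone and does not react further.

Step 6
Reactants: 7 aryl (1R,5R)-cis-carveyl ether
Product: 8 C3-terpenyl phenol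
Conditions: PhNEt2, 180 °C, sealed tube
Reagents that add atoms: none
Why: The aromatic Claisen rearrangement can reach only the free ortho carbon (the other carries the acyl group) and is suprafacial on the cyclohexenyl unit, so the new aryl–carbon bond forms on the face the oxygen leaves and the aryl group ends up cis to the isopropenyl group before enolisation restores the phenol.

Step 7
Reactants: 8 C3-terpenyl phenol
Product: 9 cis-fused hexahydrodibenzofuran 1-O-TBS ether
Conditions: Amberlyst-15 (H+ form), CH2Cl2, 0 °C to rt, stopped at full conversion
Reagents that add atoms: none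
Why: In this acid-catalysed Markovnikov hydroalkoxylation (5-exo-trig) the tertiary cation from the trisubstituted ring alkene is trapped by the adjacent phenol faster than anything happens at the isopropenyl group, the short tether allows only cis ring fusion so the neighbouring aryl-bearing carbon sets the new quaternary centre, and the silyl ether keeps the other flanking oxygen out of play.

Step 8
Reactants: 9 cis-fused hexahydrodibenzofuran 1-O-TBS ether
Product: 10 hexahydrodibenzofuran-1,3-diol
Conditions: TBAF, AcOH, THF, 0 °C
Reagents that add atoms: none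
Why: Fluoride cleaves the aryl silyl ether through the strong Si–F bond, and the acetic acid buffer protonates the phenoxide at once.

Step 9
Reactants: 10 hexahydrodibenzofuran-1,3-diol; 11 3-chloro-3-methylbut-1-yne
Product: 12 bis(1,1-dimethylpropargyl) ether
Conditions: 11 (6 equiv), DBU, CuCl2·2H2O (cat.), MeCN, N2, 0 °C to rt
Reagents that add atoms: none
Why: In this copper-catalysed propargylic etherification the tertiary propargylic chloride becomes a copper allenylidene-type electrophile that the DBU-generated phenoxides capture at the tertiary carbon, and excess reagent is used because the phenol chelated to the ketone reacts more slowly than the free one.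

Step 10
Reactants: 12 bis(1,1-dimethylpropargyl) ether
Product: 13 bis(1,1-dimethylallyl) ether (key-step precursor)
Conditions: H2 (1 atm), Lindlar catalyst, quinoline, EtOAc, 0 °C; filtered and concentrated cold, used at once
Reagents that add atoms: none
Why: Lindlar semi-hydrogenation on the poisoned palladium reduces the two terminal alkynes to vinyl groups and should leave the 1,1-disubstituted isopropenyl alkene, the ketone and the aryl ethers alone.

Step 11
Reactants: 13 bis(1,1-dimethylallyl) ether (key-step precursor)
Product: 15 gem-diprenyl dearomatised dihydrofuran (vinylogous ester), via monoprenyl phenol monoether 14 (not isolated)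
Conditions: degassed PhMe, PhNEt2 (1 equiv), 105 °C, sealed tube
Reagents that add atoms: none
Why: Each 1,1-dimethylallyl aryl ether undergoes a concerted [3,3] sigmatropic shift through a chair-like transition state, which can deliver the allyl unit only to an ortho carbon and turns it into a normal prenyl group; the first shift is followed by enolisation to phenol 14, and the second places another prenyl group on the same carbon to give a 2,2-disubstituted cyclohexadienone that cannot rearomatise and settles as the enolised, hydrogen-bonded triketone form 15. The closest known reactions are the aromatic Claisen rearrangement of 1,1-dimethylallyl aryl ethers to ortho-prenyl phenols and the dearomatising Claisen shift to an already substituted ortho carbon of acylphloroglucinol ethers. No ring is closed and no stereocentre is created, since the new quaternary carbon carries two identical prenyl groups and the three existing centres lie away from the reacting atoms. Regioselectivity is the only requirement and the substitution pattern secures it: the carbon between the two ether oxygens is the single unsubstituted ortho position of both, while shifts to the acyl- or terpene-bearing carbons give crowded dienones that can revert. The neutral, amine-buffered medium should suppress ionisation of the tertiary allylic ethers, so the isopropenyl group and the tertiary alkyl aryl ether are expected to survive.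

Step 12
Reactants: 15 gem-diprenyl dearomatised dihydrofuran (vinylogous ester)
Product: 16 target (CNP0324849.1)
Conditions: LiOH·H2O (10 equiv), 1,4-dioxane/H2O (3:1), Ar, 70 °C; then 1 M HCl, 0 °C, to pH 3 and immediate extraction
Reagents that add atoms: lithium hydroxide, [Li+].[OH-]
Why: In this vinylogous ester saponification (addition–elimination) hydroxide adds to the alkoxy-bearing ring carbon C6', the tetrahedral intermediate expels the tethered tertiary alkoxide with its C–O bond and configuration intact, and formation of the doubly deprotonated trione should make the opening irreversible until cold acidification releases the target.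

**Compound list**

1 | (R)-(−)-carvone, (5R)-2-methyl-5-(prop-1-en-2-yl)cyclohex-2-en-1-one | C=C(C)[C@H]1CC(=O)C(C)=CC1 | starting material
2 | (1R,5R)-cis-carveol, (1R,5R)-2-methyl-5-(prop-1-en-2-yl)cyclohex-2-en-1-ol, OH cis to isopropenyl | C=C(C)[C@H]1C[C@@H](O)C(C)=CC1 | intermediate
3 | (1S,5R)-trans-carveyl 4-nitrobenzoate, ester oxygen trans to isopropenyl | C=C(C)[C@H]1C[C@H](OC(=O)c2ccc(cc2)[N+](=O)[O-])C(C)=CC1 | intermediate
4 | (1S,5R)-trans-carveol, (1S,5R)-2-methyl-5-(prop-1-en-2-yl)cyclohex-2-en-1-ol, OH trans to isopropenyl | C=C(C)[C@H]1C[C@H](O)C(C)=CC1 | intermediate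
5 | phloroisobutyrophenone, 2-methyl-1-(2,4,6-trihydroxyphenyl)propan-1-one | CC(C)C(=O)c1c(O)cc(O)cc1O | starting material
6 | 4-O-TBS-phloroisobutyrophenone, 1-[4-(tert-butyldimethylsilyloxy)-2,6-dihydroxyphenyl]-2-methylpropan-1-one | CC(C)C(=O)c1c(O)cc(O[Si](C)(C)C(C)(C)C)cc1O | intermediate
7 | aryl (1R,5R)-cis-carveyl ether, 1-[4-(tert-butyldimethylsilyloxy)-2-hydroxy-6-{[(1R,5R)-2-methyl-5-(prop-1-en-2-yl)cyclohex-2-en-1-yl]oxy}phenyl]-2-methylpropan-1-one, ether oxygen cis to isopropenyl | C=C(C)[C@H]1C[C@@H](Oc2cc(O[Si](C)(C)C(C)(C)C)cc(O)c2C(=O)C(C)C)C(C)=CC1 | intermediate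
8 | C3-terpenyl phenol, 1-{4-(tert-butyldimethylsilyloxy)-2,6-dihydroxy-3-[(1S,5S)-2-methyl-5-(prop-1-en-2-yl)cyclohex-2-en-1-yl]phenyl}-2-methylpropan-1-one, aryl cis to isopropenyl | C=C(C)[C@H]1CC=C(C)[C@@H](c2c(O)c(C(=O)C(C)C)c(O)cc2O[Si](C)(C)C(C)(C)C)C1 | intermediate
9 | cis-fused hexahydrodibenzofuran 1-O-TBS ether, 1-[(5aR,8S,9aR)-1-(tert-butyldimethylsilyloxy)-3-hydroxy-5a-methyl-8-(prop-1-en-2-yl)-5a,6,7,8,9,9a-hexahydrodibenzo[b,d]furan-4-yl]-2-methylpropan-1-one | C=C(C)[C@H]1CC[C@@]2(C)Oc3c(C(=O)C(C)C)c(O)cc(O[Si](C)(C)C(C)(C)C)c3[C@H]2C1 | intermediate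
10 | hexahydrodibenzofuran-1,3-diol, 1-[(5aR,8S,9aR)-1,3-dihydroxy-5a-methyl-8-(prop-1-en-2-yl)-5a,6,7,8,9,9a-hexahydrodibenzo[b,d]furan-4-yl]-2-methylpropan-1-one | C=C(C)[C@H]1CC[C@@]2(C)Oc3c(C(=O)C(C)C)c(O)cc(O)c3[C@H]2C1 | intermediate
11 | 3-chloro-3-methylbut-1-yne | CC(C)(Cl)C#C | starting material
12 | bis(1,1-dimethylpropargyl) ether, 1-[(5aR,8S,9aR)-5a-methyl-1,3-bis[(2-methylbut-3-yn-2-yl)oxy]-8-(prop-1-en-2-yl)-5a,6,7,8,9,9a-hexahydrodibenzo[b,d]furan-4-yl]-2-methylpropan-1-one | C=C(C)[C@H]1CC[C@@]2(C)Oc3c(C(=O)C(C)C)c(OC(C)(C)C#C)cc(OC(C)(C)C#C)c3[C@H]2C1 | intermediate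
13 | bis(1,1-dimethylallyl) ether (key-step precursor), 1-[(5aR,8S,9aR)-5a-methyl-1,3-bis[(2-methylbut-3-en-2-yl)oxy]-8-(prop-1-en-2-yl)-5a,6,7,8,9,9a-hexahydrodibenzo[b,d]furan-4-yl]-2-methylpropan-1-one | C=C(C)[C@H]1CC[C@@]2(C)Oc3c(C(=O)C(C)C)c(OC(C)(C)C=C)cc(OC(C)(C)C=C)c3[C@H]2C1 | intermediate
14 | monoprenyl phenol monoether, 1-[(5aR,8S,9aR)-1-hydroxy-5a-methyl-3-[(2-methylbut-3-en-2-yl)oxy]-2-(3-methylbut-2-en-1-yl)-8-(prop-1-en-2-yl)-5a,6,7,8,9,9a-hexahydrodibenzo[b,d]furan-4-yl]-2-methylpropan-1-one | C=C(C)[C@H]1CC[C@@]2(C)Oc3c(C(=O)C(C)C)c(OC(C)(C)C=C)c(CC=C(C)C)c(O)c3[C@H]2C1 | intermediate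
15 | gem-diprenyl dearomatised dihydrofuran (vinylogous ester), (5aR,8S,9aR)-3-hydroxy-5a-methyl-2,2-bis(3-methylbut-2-en-1-yl)-4-(2-methylpropanoyl)-8-(prop-1-en-2-yl)-5a,6,7,8,9,9a-hexahydrodibenzo[b,d]furan-1(2H)-one | C=C(C)[C@H]1CC[C@@]2(C)OC3=C([C@H]2C1)C(=O)C(CC=C(C)C)(CC=C(C)C)C(O)=C3C(=O)C(C)C | intermediate
16 | target CNP0324849.1, 3,5-dihydroxy-4-[(1R,2R,5S)-2-hydroxy-2-methyl-5-(prop-1-en-2-yl)cyclohexyl]-6,6-bis(3-methylbut-2-en-1-yl)-2-(2-methylpropanoyl)cyclohexa-2,4-dien-1-one | C=C(C)[C@H]1CC[C@@](C)(O)[C@@H](C2=C(O)C(CC=C(C)C)(CC=C(C)C)C(=O)C(C(=O)C(C)C)=C2O)C1 | target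

**Step count and risk**

Total steps: 12. Longest linear sequence: 11 steps (from 1 through steps 1–3 and 5–12).

Steps most likely to fail:

Step 12. The enol of 15 is ionised by the base before hydroxide can add, and the carbon to be attacked is flanked by the acyl group and a tertiary alkoxy group. The addition may therefore be too slow, and forcing it may bring retro-Claisen cleavage at the acyl group or around the non-enolisable C3'. The fallback sets out from 15 and comes back at 16. The acidic enol would first be capped by Mitsunobu O-allylation (allyl alcohol, PPh3, DIAD, THF) to give the neutral C4'-O-allyl enol ether F1. In this uncharged bis(vinylogous ester) the allyloxy-bearing carbon adjoins the gem-diprenyl centre and is screened on both faces, so LiOH in aqueous dioxane near room temperature should add at C6' and open the dihydrofuran to the ring-opened allyl enol ether F2. Pd(PPh3)4 with morpholine in THF would then remove the allyl group and give 16.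

Step 11. The tertiary allylic ethers may ionise instead of rearranging (loss of isoprene, or recombination with formal [1,3] shift), or the second shift onto the now substituted carbon may stall or be diverted to the acyl-bearing carbon. The fallback sets out from 10 and comes back at 15. It is a direct dearomatising C-alkylation: 10 would be treated with prenyl bromide (about 2.2 equiv) and aqueous KOH at 0 °C. The phenoxide is alkylated at its only free ring carbon to give the C-prenyl diol F3, whose phenoxide is alkylated again at the same carbon, giving 15 after acidification. O-Prenylated material is the side product to be separated.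

Step 9. The phenol hydrogen-bonded to the ketone may etherify incompletely, so that the reaction stops at a mono-ether. The fallback sets out from 10 and comes back at 13. It is a Tsuji–Trost-type O-allylation with tert-butyl 2-methylbut-3-en-2-yl carbonate F4 (prepared from 2-methylbut-3-en-2-ol, n-BuLi and Boc2O) and catalytic Pd(PPh3)4 in THF at 0 °C. Ionisation of the carbonate releases tert-butoxide, which is basic enough to deprotonate the chelated phenol, and the phenoxides attack the more substituted terminus of the π-prenylpalladium complex. This should give 13 directly and bypass 12 and the semi-hydrogenation.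

**Further compounds**

F1 | step 12 | C4'-O-allyl enol ether of 15 | C=C(C)[C@H]1CC[C@@]2(C)OC3=C([C@H]2C1)C(=O)C(CC=C(C)C)(CC=C(C)C)C(OCC=C)=C3C(=O)C(C)C
F2 | step 12 | ring-opened allyl enol ether (C4'-O-allyl ether of 16) | C=C(C)[C@H]1CC[C@@](C)(O)[C@@H](C2=C(O)C(CC=C(C)C)(CC=C(C)C)C(OCC=C)=C(C(=O)C(C)C)C2=O)C1
F3 | step 11 | C-prenyl diol, 2-(3-methylbut-2-en-1-yl) derivative of 10 | C=C(C)[C@H]1CC[C@@]2(C)Oc3c(C(=O)C(C)C)c(O)c(CC=C(C)C)c(O)c3[C@H]2C1
F4 | step 9 | tert-butyl 2-methylbut-3-en-2-yl carbonate | C=CC(C)(C)OC(=O)OC(C)(C)C
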